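**Plan**

- Retrosynthesis: the acid is traced back to a C1 acetate, then the O1–O2 bond of the dioxolane is cut to give di-tertiary 1,3-diol 23. Two identical alkyne cycles cut C1–C2, C2–C3 and C3–CH3, then C3–C4, C4–C5 and C5–CH3. A Wittig disconnection at C10=C11 leaves (R)-citronellal 3 and bromide 1.
- Enabling feature: in the ring O1–O2–C3–C4–C5 both oxygen-bearing carbons, C3 (CH3, C2H2 arm) and C5 (CH3, C6H2 chain), are fully substituted. Each can therefore be carried as a tertiary alcohol of fixed configuration, and the only ring can be closed between O1 and O2 without breaking a C–O bond.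
- Forward: citronellal is homologated to alkyne 4 (adds C4), and ozonolysis/Wittig attaches C11–C15 with the phenyl ring. The cycle alkyne → carboalumination/formaldehyde → Sharpless epoxidation → hydride opening is then run twice, building C5 first and C3 second.
- The chain is complete at diol 21; acetylation, desilylation, O–O closure (the single ring), deacetylation and oxidation of C1 finish the synthesis.
- Stereochemistry: C7 is the stereocentre of (R)-citronellal. C5 and C3 come from two Sharpless epoxidations with D-(−)-diethyl tartrate, each read out by C2-selective hydride opening, and the ring closure retains both.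

Key step: step 17

Remark: C1–C15 denote the target chain throughout (C1 carboxyl carbon, C15 benzylic carbon). The spatial arrangement at C3 is constant from 20 to 28, but its descriptor is S while C1 is at the alcohol level (21–26) and R in 27 and 28, because the ranking of C2 and C4 changes.
Remark: the two tertiary hydroxyls of 23 are assumed to be fluorinated indiscriminately; either mono-hypofluorite closes to the same dioxolane, and 24 is drawn as the O3 isomer.

**Route**

Step 1
Reactants: 1 (5-bromopentyl)benzene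
Product: 2 (5-phenylpentyl)triphenylphosphonium bromide
Conditions: PPh3, MeCN, reflux
Reagents that add atoms: triphenylphosphine, c1ccc(cc1)P(c1ccccc1)c1ccccc1
Why: Phosphonium salt formation by SN2 attack of the phosphine on the unhindered primary bromide is routine and gives the Wittig partner that carries C11–C15 and the phenyl ring.

Step 2
Reactants: 3 (R)-citronellal
Product: 4 (4R)-4,8-dimethylnon-7-en-1-yne
Conditions: dimethyl (1-diazo-2-oxopropyl)phosphonate, K2CO3, MeOH, 0 °C → rt
Reagents that add atoms: dimethyl (1-diazo-2-oxopropyl)phosphonate, COP(=O)(OC)C(=[N+]=[N-])C(C)=O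
Why: The Ohira–Bestmann variant of the Seyferth–Gilbert homologation turns the aldehyde into a terminal alkyne under carbonate conditions, adding C4 and leaving the β-stereocentre (the future C7, taken from the chiral pool) untouched.

Step 3
Reactants: 4 (4R)-4,8-dimethylnon-7-en-1-yne
Product: 6 (4R)-4-methylhept-6-ynal, via secondary ozonide 5 (not isolated)
Conditions: O3, CH2Cl2, −78 °C (Solvent Red 23 end point); then PPh3, −78 °C → rt; the volatile aldehyde is used crude
Reagents that add atoms: ozone, [O-][O+]=O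
Why: Ozonolysis with reductive work-up cleaves the electron-rich trisubstituted alkene much faster than the terminal alkyne, and the dye end point should stop the oxidation before the triple bond is attacked.

Step 4
Reactants: 6 (4R)-4-methylhept-6-ynal; 2 (5-phenylpentyl)triphenylphosphonium bromide
Product: 8 (4R,7Z)-4-methyl-12-phenyldodec-7-en-1-yne, via phosphonium ylide 7 (not isolated)
Conditions: 2, NaN(SiMe3)2, THF, 0 °C; then 6, −78 °C → rt
Reagents that add atoms: none
Why: A Wittig reaction of the non-stabilised ylide 7 joins C10 to C11, the preformed ylide being too weak a base to consume the alkyne C–H; the alkene should be mainly Z, which is of no consequence because step 8 saturates it.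

Step 5
Reactants: 8 (4R,7Z)-4-methyl-12-phenyldodec-7-en-1-yne
Product: 10 (2E,5R,8Z)-3,5-dimethyl-13-phenyltrideca-2,8-dien-1-ol, via alkenylalane 9 (not isolated)
Conditions: AlMe3, (C5H5)2ZrCl2 (0.25 equiv), CH2Cl2, 0 °C → rt; then (CH2O)n, 0 °C → rt; aq. HCl work-up
Reagents that add atoms: trimethylaluminium, C[Al](C)C; formaldehyde (as paraformaldehyde), C=O
Why: Negishi zirconium-catalysed carboalumination adds CH3 and Al syn across the terminal alkyne with Al on the terminal carbon (alkenylalane 9), and capture by formaldehyde with retention gives the E-trisubstituted allylic alcohol, while the internal Z-alkene does not carbometalate.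

Step 6
Reactants: 10 (2E,5R,8Z)-3,5-dimethyl-13-phenyltrideca-2,8-dien-1-ol
Product: 11 (2R,3R,5R,8Z)-2,3-epoxy-3,5-dimethyl-13-phenyltridec-8-en-1-ol
Conditions: Ti(OiPr)4 (10 mol %), D-(−)-diethyl tartrate (12 mol %), t-BuOOH, 4 Å molecular sieves, CH2Cl2, −20 °C
Reagents that add atoms: tert-butyl hydroperoxide, CC(C)(C)OO
Why: The Sharpless asymmetric epoxidation acts only on the allylic alcohol, and with the D-(−)-tartrate ligand oxygen should be delivered to the face that gives the (2R,3R)-epoxide (the mirror image of the (2S,3S) outcome of E-3-methyl-2-alkenols with the L-(+)-ester), which fixes the quaternary carbon that becomes C5 under reagent control.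

Step 7
Reactants: 11 (2R,3R,5R,8Z)-2,3-epoxy-3,5-dimethyl-13-phenyltridec-8-en-1-ol
Product: 12 (3R,5R,8Z)-3,5-dimethyl-13-phenyltridec-8-ene-1,3-diol
Conditions: NaAlH2(OCH2CH2OCH3)2, THF, 0 °C → rt
Reagents that add atoms: none
Why: In the hydroxyl-directed reduction of a 2,3-epoxy alcohol with NaAlH2(OCH2CH2OCH3)2 the alkoxy-bound aluminate delivers hydride to C2, which is also the less substituted epoxide carbon, so the 1,3-diol forms with the tertiary C–O bond and its configuration intact.

Step 8
Reactants: 12 (3R,5R,8Z)-3,5-dimethyl-13-phenyltridec-8-ene-1,3-diol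
Product: 13 (3R,5R)-3,5-dimethyl-13-phenyltridecane-1,3-diol
Conditions: H2 (1 atm), 10% Pd/C, EtOAc, rt
Reagents that add atoms: none
Why: Heterogeneous catalytic hydrogenation saturates the isolated disubstituted alkene at balloon pressure without touching the phenyl ring or the alcohols, erasing the E/Z question of step 4.

Step 9
Reactants: 13 (3R,5R)-3,5-dimethyl-13-phenyltridecane-1,3-diol
Product: 14 (3R,5R)-3,5-dimethyl-13-phenyl-1,3-bis(triethylsilyloxy)tridecane
Conditions: Et3SiOTf, 2,6-lutidine, CH2Cl2, −78 → 0 °C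
Reagents that add atoms: triethylsilyl trifluoromethanesulfonate, CC[Si](CC)(CC)OS(=O)(=O)C(F)(F)F
Why: The silyl triflate silylates the primary and the hindered tertiary hydroxyl alike (silyl ether formation), so that no free β-alkoxide is present to trigger retro-aldol cleavage once C3 is an aldehyde.

Step 10
Reactants: 14 (3R,5R)-3,5-dimethyl-13-phenyl-1,3-bis(triethylsilyloxy)tridecane
Product: 16 (3R,5R)-3,5-dimethyl-13-phenyl-3-(triethylsilyloxy)tridecanal, via alkoxysulfonium chloride 15 (not isolated)
Conditions: (COCl)2, DMSO, CH2Cl2, −78 → −35 °C; then Et3N, −78 °C → rt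
Reagents that add atoms: none
Why: Under Swern conditions a primary triethylsilyl ether is cleaved by the chlorosulfonium reagent and oxidised directly to the aldehyde through alkoxysulfonium salt 15, whereas the hindered tertiary silyl ether is not attacked, so a single operation unmasks and oxidises C3.

Step 11
Reactants: 16 (3R,5R)-3,5-dimethyl-13-phenyl-3-(triethylsilyloxy)tridecanal
Product: 17 (4R,6R)-4,6-dimethyl-14-phenyl-4-(triethylsilyloxy)tetradec-1-yne
Conditions: dimethyl (1-diazo-2-oxopropyl)phosphonate, K2CO3, MeOH/THF, 0 °C → rt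
Reagents that add atoms: dimethyl (1-diazo-2-oxopropyl)phosphonate, COP(=O)(OC)C(=[N+]=[N-])C(C)=O
Why: The same Ohira–Bestmann homologation as in step 2 adds C2; the β-oxygen is silylated, so retro-aldol cleavage is excluded, and the β-carbon is quaternary, so nothing can epimerise.

Step 12
Reactants: 17 (4R,6R)-4,6-dimethyl-14-phenyl-4-(triethylsilyloxy)tetradec-1-yne
Product: 19 (2E,5R,7R)-3,5,7-trimethyl-15-phenyl-5-(triethylsilyloxy)pentadec-2-en-1-ol, via alkenylalane 18 (not isolated)
Conditions: AlMe3, (C5H5)2ZrCl2 (0.5 equiv), CH2Cl2, rt; then (CH2O)n, 0 °C → rt; cold aq. NH4Cl/HCl work-up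
Reagents that add atoms: trimethylaluminium, C[Al](C)C; formaldehyde (as paraformaldehyde), C=O
Why: A second Negishi carboalumination with formaldehyde capture, syn and regioselective as in step 5, installs the C3 methyl group and C1 as an E-allylic alcohol, silyl ethers being tolerated by AlMe3/(C5H5)2ZrCl2.

Step 13
Reactants: 19 (2E,5R,7R)-3,5,7-trimethyl-15-phenyl-5-(triethylsilyloxy)pentadec-2-en-1-ol
Product: 20 (2R,3R,5R,7R)-2,3-epoxy-3,5,7-trimethyl-15-phenyl-5-(triethylsilyloxy)pentadecan-1-ol
Conditions: Ti(OiPr)4 (10 mol %), D-(−)-diethyl tartrate (12 mol %), t-BuOOH, 4 Å molecular sieves, CH2Cl2, −20 °C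
Reagents that add atoms: tert-butyl hydroperoxide, CC(C)(C)OO
Why: A second Sharpless asymmetric epoxidation with the D-(−)-tartrate ligand should again give the (2R,3R)-epoxide under reagent control, the two existing stereocentres being too remote (C5 is separated from the alkene by a CH2 group) to override the catalyst, and this fixes the configuration of C3.

Step 14
Reactants: 20 (2R,3R,5R,7R)-2,3-epoxy-3,5,7-trimethyl-15-phenyl-5-(triethylsilyloxy)pentadecan-1-ol
Product: 21 (3S,5R,7R)-3,5,7-trimethyl-15-phenyl-5-(triethylsilyloxy)pentadecane-1,3-diol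
Conditions: NaAlH2(OCH2CH2OCH3)2, THF, 0 °C → rt
Reagents that add atoms: none
Why: Hydroxyl-directed hydride opening at C2 as in step 7 gives the tertiary C3 carbinol with its C–O bond intact, and the silyl ether is inert to the aluminate.

Step 15
Reactants: 21 (3S,5R,7R)-3,5,7-trimethyl-15-phenyl-5-(triethylsilyloxy)pentadecane-1,3-diol
Product: 22 (3S,5R,7R)-3-hydroxy-3,5,7-trimethyl-15-phenyl-5-(triethylsilyloxy)pentadecyl acetate
Conditions: Ac2O, pyridine, CH2Cl2, 0 °C → rt
Reagents that add atoms: acetic anhydride, CC(=O)OC(C)=O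
Why: Acetylation with Ac2O/pyridine in the absence of an acyl-transfer catalyst is selective for the primary over the tertiary hydroxyl and masks C1 as an ester that should be inert to F2 and HF.

Step 16
Reactants: 22 (3S,5R,7R)-3-hydroxy-3,5,7-trimethyl-15-phenyl-5-(triethylsilyloxy)pentadecyl acetate
Product: 23 (3S,5R,7R)-3,5-dihydroxy-3,5,7-trimethyl-15-phenylpentadecyl acetate
Conditions: HF·pyridine, pyridine, THF, 0 °C → rt
Reagents that add atoms: none
Why: Fluoride-induced desilylation, driven by Si–F bond formation and buffered with pyridine, frees the C5 hydroxyl without ionising either tertiary carbinol or cleaving the acetate.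

Step 17
Reactants: 23 (3S,5R,7R)-3,5-dihydroxy-3,5,7-trimethyl-15-phenylpentadecyl acetate
Product: 25 2-[(3S,5R)-3,5-dimethyl-5-[(2R)-2-methyl-10-phenyldecyl]-1,2-dioxolan-3-yl]ethyl acetate, via tertiary hypofluorite 24 (not isolated)
Conditions: F2 (10% in N2, 1.05 equiv), CsF, EtCN (dilute), −78 °C; N2 purge; −78 → −30 °C
Reagents that add atoms: none
Why: Proposed new method: F2 should convert one of the two fluoride-hydrogen-bonded tertiary hydroxyls of 23 into a hypofluorite (24), in which oxygen is the positive end of the O–F bond, and the neighbouring hydroxyl should then displace fluoride at that oxygen, forming O1–O2. The closest known reaction types are the preparation of tert-butyl and methyl hypofluorite from the alcohols and F2 in nitrile solvents, their behaviour as electrophilic alkoxylating agents, and the formation of a perfluoroalkyl peroxide from a hypofluorite and a fluoride-generated alkoxide. The 1,2-dioxolane closes by a 5-exo-tet substitution at oxygen, the O–F bond lying outside the forming ring. No stereocentre is created and neither the C3–O nor the C5–O bond is broken, so the configurations set in steps 6 and 13 are carried over with retention. The step needs O-fluorination to outrun fluorination of the phenyl ring and of the tertiary C7–H bond, and ring closure to outrun β-scission of the hypofluorite; this should be secured by one equivalent of dilute F2 at −78 °C, activation of the O–H groups by fluoride, the absence of a carbinol hydrogen (no loss of HF to a carbonyl) and the 1,3-placement of the two oxygens.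

Step 18
Reactants: 25 2-[(3S,5R)-3,5-dimethyl-5-[(2R)-2-methyl-10-phenyldecyl]-1,2-dioxolan-3-yl]ethyl acetate
Product: 26 2-[(3S,5R)-3,5-dimethyl-5-[(2R)-2-methyl-10-phenyldecyl]-1,2-dioxolan-3-yl]ethanol
Conditions: K2CO3, MeOH, 0 °C → rt
Reagents that add atoms: none
Why: Carbonate-catalysed transesterification with methanol removes the acetate, and because neither peroxide-bearing carbon of the dioxolane carries a hydrogen the base-induced Kornblum–DeLaMare fragmentation is not available.

Step 19
Reactants: 26 2-[(3S,5R)-3,5-dimethyl-5-[(2R)-2-methyl-10-phenyldecyl]-1,2-dioxolan-3-yl]ethanol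
Product: 28 2-[(3R,5R)-3,5-dimethyl-5-[(2R)-2-methyl-10-phenyldecyl]-1,2-dioxolan-3-yl]acetic acid, via dioxolane acetaldehyde 27 (not isolated)
Conditions: TEMPO (20 mol %), PhI(OAc)2, MeCN/H2O, rt
Reagents that add atoms: water, O
Why: Nitroxyl-catalysed oxidation with PhI(OAc)2 in aqueous acetonitrile takes the primary alcohol through aldehyde 27 and its hydrate to the carboxylic acid under mildly acidic, non-reducing conditions that a dialkyl peroxide should tolerate.

**Compound list**

1 | (5-bromopentyl)benzene | BrCCCCCc1ccccc1 | starting material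
2 | (5-phenylpentyl)triphenylphosphonium bromide | [Br-].c1ccc(cc1)CCCCC[P+](c1ccccc1)(c1ccccc1)c1ccccc1 | intermediate
3 | (R)-citronellal, (3R)-3,7-dimethyloct-6-enal | C[C@H](CCC=C(C)C)CC=O | starting material
4 | (4R)-4,8-dimethylnon-7-en-1-yne | C[C@H](CCC=C(C)C)CC#C | intermediate
5 | 3,3-dimethyl-5-[(3R)-3-methylhex-5-yn-1-yl]-1,2,4-trioxolane (secondary ozonide, both C5 epimers) | C[C@H](CCC1OOC(C)(C)O1)CC#C | intermediate (not isolated)
6 | (4R)-4-methylhept-6-ynal | C[C@H](CCC=O)CC#C | intermediate
7 | (5-phenylpentylidene)triphenylphosphorane | c1ccc(cc1)CCCCC=P(c1ccccc1)(c1ccccc1)c1ccccc1 | intermediate (not isolated)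
8 | (4R,7Z)-4-methyl-12-phenyldodec-7-en-1-yne | C[C@H](CC/C=C\CCCCc1ccccc1)CC#C | intermediate
9 | dimethyl[(1E,4R,7Z)-2,4-dimethyl-12-phenyldodeca-1,7-dien-1-yl]alane | C[C@H](CC/C=C\CCCCc1ccccc1)C/C(C)=C/[Al](C)C | intermediate (not isolated)
10 | (2E,5R,8Z)-3,5-dimethyl-13-phenyltrideca-2,8-dien-1-ol | C[C@H](CC/C=C\CCCCc1ccccc1)C/C(C)=C/CO | intermediate
11 | (2R,3R,5R,8Z)-2,3-epoxy-3,5-dimethyl-13-phenyltridec-8-en-1-ol | C[C@H](CC/C=C\CCCCc1ccccc1)C[C@]1(C)[C@@H](CO)O1 | intermediate
12 | (3R,5R,8Z)-3,5-dimethyl-13-phenyltridec-8-ene-1,3-diol | C[C@H](CC/C=C\CCCCc1ccccc1)C[C@](O)(C)CCO | intermediate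
13 | (3R,5R)-3,5-dimethyl-13-phenyltridecane-1,3-diol | C[C@H](CCCCCCCCc1ccccc1)C[C@](O)(C)CCO | intermediate
14 | (3R,5R)-3,5-dimethyl-13-phenyl-1,3-bis(triethylsilyloxy)tridecane | C[C@H](CCCCCCCCc1ccccc1)C[C@](O[Si](CC)(CC)CC)(C)CCO[Si](CC)(CC)CC | intermediate
15 | dimethyl{[(3R,5R)-3,5-dimethyl-13-phenyl-3-(triethylsilyloxy)tridecyl]oxy}sulfonium chloride | C[C@H](CCCCCCCCc1ccccc1)C[C@](O[Si](CC)(CC)CC)(C)CCO[S+](C)C.[Cl-] | intermediate (not isolated)
16 | (3R,5R)-3,5-dimethyl-13-phenyl-3-(triethylsilyloxy)tridecanal | C[C@H](CCCCCCCCc1ccccc1)C[C@](O[Si](CC)(CC)CC)(C)CC=O | intermediate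
17 | (4R,6R)-4,6-dimethyl-14-phenyl-4-(triethylsilyloxy)tetradec-1-yne | C[C@H](CCCCCCCCc1ccccc1)C[C@](O[Si](CC)(CC)CC)(C)CC#C | intermediate
18 | dimethyl[(1E,4R,6R)-2,4,6-trimethyl-14-phenyl-4-(triethylsilyloxy)tetradec-1-en-1-yl]alane | C[C@H](CCCCCCCCc1ccccc1)C[C@](O[Si](CC)(CC)CC)(C)C/C(C)=C/[Al](C)C | intermediate (not isolated)
19 | (2E,5R,7R)-3,5,7-trimethyl-15-phenyl-5-(triethylsilyloxy)pentadec-2-en-1-ol | C[C@H](CCCCCCCCc1ccccc1)C[C@](O[Si](CC)(CC)CC)(C)C/C(C)=C/CO | intermediate
20 | (2R,3R,5R,7R)-2,3-epoxy-3,5,7-trimethyl-15-phenyl-5-(triethylsilyloxy)pentadecan-1-ol | C[C@H](CCCCCCCCc1ccccc1)C[C@](O[Si](CC)(CC)CC)(C)C[C@]1(C)[C@@H](CO)O1 | intermediate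
21 | (3S,5R,7R)-3,5,7-trimethyl-15-phenyl-5-(triethylsilyloxy)pentadecane-1,3-diol | C[C@H](CCCCCCCCc1ccccc1)C[C@](O[Si](CC)(CC)CC)(C)C[C@](C)(CCO)O | intermediate
22 | (3S,5R,7R)-3-hydroxy-3,5,7-trimethyl-15-phenyl-5-(triethylsilyloxy)pentadecyl acetate | C[C@H](CCCCCCCCc1ccccc1)C[C@](O[Si](CC)(CC)CC)(C)C[C@](C)(CCOC(C)=O)O | intermediate
23 | (3S,5R,7R)-3,5-dihydroxy-3,5,7-trimethyl-15-phenylpentadecyl acetate | C[C@H](CCCCCCCCc1ccccc1)C[C@](O)(C)C[C@](C)(CCOC(C)=O)O | intermediate (precursor of the key step)
24 | (3S,5R,7R)-3-(fluorooxy)-5-hydroxy-3,5,7-trimethyl-15-phenylpentadecyl acetate | C[C@H](CCCCCCCCc1ccccc1)C[C@](O)(C)C[C@](C)(CCOC(C)=O)OF | intermediate (not isolated)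
25 | 2-[(3S,5R)-3,5-dimethyl-5-[(2R)-2-methyl-10-phenyldecyl]-1,2-dioxolan-3-yl]ethyl acetate | C[C@H](CCCCCCCCc1ccccc1)C[C@]1(C)C[C@](C)(CCOC(C)=O)OO1 | intermediate (product of the key step)
26 | 2-[(3S,5R)-3,5-dimethyl-5-[(2R)-2-methyl-10-phenyldecyl]-1,2-dioxolan-3-yl]ethanol | C[C@H](CCCCCCCCc1ccccc1)C[C@]1(C)C[C@](C)(CCO)OO1 | intermediate
27 | 2-[(3R,5R)-3,5-dimethyl-5-[(2R)-2-methyl-10-phenyldecyl]-1,2-dioxolan-3-yl]acetaldehyde | C[C@H](CCCCCCCCc1ccccc1)C[C@]1(C)C[C@](C)(CC=O)OO1 | intermediate (not isolated)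
28 | 2-[(3R,5R)-3,5-dimethyl-5-[(2R)-2-methyl-10-phenyldecyl]-1,2-dioxolan-3-yl]acetic acid (CNP0311791.1) | C[C@H](CCCCCCCCc1ccccc1)C[C@]1(C)C[C@](C)(CC(=O)O)OO1 | target

**Step count**

Total: 19 steps. Longest linear sequence: 18 steps (steps 2–19, from (R)-citronellal 3); step 1 is a one-step side branch.

**Steps most likely to fail**

1. Step 17 (proposed new method). Fluorination of the phenyl ring or of the tertiary C7–H bond may outrun O-fluorination, or the hypofluorite may undergo β-scission before the second hydroxyl attacks oxygen. The fallback builds the dioxolane by C–O bond formation with known reactions, at the cost of stereocontrol at both ring carbons. It sets out from aldehyde 16 and rejoins the route at target 28.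
   - Addition of MeMgBr to 16 would give (4R,6R)-4,6-dimethyl-14-phenyl-4-(triethylsilyloxy)tetradecan-2-ol F1.
   - Dess–Martin periodinane would give (4R,6R)-4,6-dimethyl-14-phenyl-4-(triethylsilyloxy)tetradecan-2-one F2.
   - Acid-catalysed perhydrolysis (50% H2O2, catalytic H2SO4, MeCN) would remove the silyl ether and replace the tertiary oxygen through the carbocation or the enone, and the hydroperoxy ketone would close to 3,5-dimethyl-5-[(2R)-2-methyl-10-phenyldecyl]-1,2-dioxolan-3-ol F3.
   - Etherification (MeOH, TsOH) would give 3-methoxy-3,5-dimethyl-5-[(2R)-2-methyl-10-phenyldecyl]-1,2-dioxolane F4.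
   - TiCl4 and 1-(tert-butyldimethylsilyloxy)-1-methoxyethene would substitute the methoxy group through the peroxycarbenium ion to give methyl 2-[(3R,5R)-3,5-dimethyl-5-[(2R)-2-methyl-10-phenyldecyl]-1,2-dioxolan-3-yl]acetate F5 together with its C3/C5 isomers. All four are diastereomers because C7 is fixed, so F5 would be separated by chromatography and saponified with LiOH in THF/H2O to 28.

2. Step 12. Carboalumination may stall beside the silyloxy-bearing quaternary carbon, the silyl ether may be cleaved by the Lewis-acidic aluminium reagent, or the alkenylalane may be protonated instead of hydroxymethylated. The fallback introduces the C3 methyl group by conjugate addition; it sets out from alkyne 17 and rejoins the route at diol 21.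
   - Deprotonation of 17 (n-BuLi) and acylation with ClCO2Me would give methyl (5R,7R)-5,7-dimethyl-15-phenyl-5-(triethylsilyloxy)pentadec-2-ynoate F6.
   - syn-Carbocupration with Me2CuLi at −78 °C would give methyl (2Z,5R,7R)-3,5,7-trimethyl-15-phenyl-5-(triethylsilyloxy)pentadec-2-enoate F7.
   - i-Bu2AlH would give (2Z,5R,7R)-3,5,7-trimethyl-15-phenyl-5-(triethylsilyloxy)pentadec-2-en-1-ol F8.
   - Because the alkene geometry is reversed, Sharpless epoxidation with L-(+)-diethyl tartrate would give (2S,3R,5R,7R)-2,3-epoxy-3,5,7-trimethyl-15-phenyl-5-(triethylsilyloxy)pentadecan-1-ol F9, which has the same C3 configuration as 20.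
   - NaAlH2(OCH2CH2OCH3)2 would open F9 at C2 to 21.

3. Step 10. The primary silyl ether may be cleaved incompletely, or the tertiary silyl ether may be lost, after which the unprotected β-hydroxy aldehyde would undergo retro-aldol cleavage or dehydration. The fallback distinguishes the two hydroxyls by orthogonal protection; it sets out from diol 13 and rejoins the route at aldehyde 16.
   - Selective acetylation of the primary alcohol (Ac2O, pyridine) would give (3R,5R)-3-hydroxy-3,5-dimethyl-13-phenyltridecyl acetate F10.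
   - Silylation of the tertiary alcohol (Et3SiOTf, 2,6-lutidine) would give (3R,5R)-3,5-dimethyl-13-phenyl-3-(triethylsilyloxy)tridecyl acetate F11.
   - Methanolysis (K2CO3, MeOH) would give (3R,5R)-3,5-dimethyl-13-phenyl-3-(triethylsilyloxy)tridecan-1-ol F12.
   - Dess–Martin periodinane would give 16.

**Further compounds**

F1 | step 17 | (4R,6R)-4,6-dimethyl-14-phenyl-4-(triethylsilyloxy)tetradecan-2-ol (both C2 epimers) | C[C@H](CCCCCCCCc1ccccc1)C[C@](O[Si](CC)(CC)CC)(C)CC(C)O
F2 | step 17 | (4R,6R)-4,6-dimethyl-14-phenyl-4-(triethylsilyloxy)tetradecan-2-one | C[C@H](CCCCCCCCc1ccccc1)C[C@](O[Si](CC)(CC)CC)(C)CC(C)=O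
F3 | step 17 | 3,5-dimethyl-5-[(2R)-2-methyl-10-phenyldecyl]-1,2-dioxolan-3-ol (C3/C5 mixture) | C[C@H](CCCCCCCCc1ccccc1)CC1(C)CC(C)(O)OO1
F4 | step 17 | 3-methoxy-3,5-dimethyl-5-[(2R)-2-methyl-10-phenyldecyl]-1,2-dioxolane (C3/C5 mixture) | C[C@H](CCCCCCCCc1ccccc1)CC1(C)CC(C)(OC)OO1
F5 | step 17 | methyl 2-[(3R,5R)-3,5-dimethyl-5-[(2R)-2-methyl-10-phenyldecyl]-1,2-dioxolan-3-yl]acetate | C[C@H](CCCCCCCCc1ccccc1)C[C@]1(C)C[C@](C)(CC(=O)OC)OO1
F6 | step 12 | methyl (5R,7R)-5,7-dimethyl-15-phenyl-5-(triethylsilyloxy)pentadec-2-ynoate | C[C@H](CCCCCCCCc1ccccc1)C[C@](O[Si](CC)(CC)CC)(C)CC#CC(=O)OC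
F7 | step 12 | methyl (2Z,5R,7R)-3,5,7-trimethyl-15-phenyl-5-(triethylsilyloxy)pentadec-2-enoate | C[C@H](CCCCCCCCc1ccccc1)C[C@](O[Si](CC)(CC)CC)(C)C/C(C)=C\C(=O)OC
F8 | step 12 | (2Z,5R,7R)-3,5,7-trimethyl-15-phenyl-5-(triethylsilyloxy)pentadec-2-en-1-ol | C[C@H](CCCCCCCCc1ccccc1)C[C@](O[Si](CC)(CC)CC)(C)C/C(C)=C\CO
F9 | step 12 | (2S,3R,5R,7R)-2,3-epoxy-3,5,7-trimethyl-15-phenyl-5-(triethylsilyloxy)pentadecan-1-ol | C[C@H](CCCCCCCCc1ccccc1)C[C@](O[Si](CC)(CC)CC)(C)C[C@]1(C)[C@H](CO)O1
F10 | step 10 | (3R,5R)-3-hydroxy-3,5-dimethyl-13-phenyltridecyl acetate | C[C@H](CCCCCCCCc1ccccc1)C[C@](O)(C)CCOC(C)=O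
F11 | step 10 | (3R,5R)-3,5-dimethyl-13-phenyl-3-(triethylsilyloxy)tridecyl acetate | C[C@H](CCCCCCCCc1ccccc1)C[C@](O[Si](CC)(CC)CC)(C)CCOC(C)=O
F12 | step 10 | (3R,5R)-3,5-dimethyl-13-phenyl-3-(triethylsilyloxy)tridecan-1-ol | C[C@H](CCCCCCCCc1ccccc1)C[C@](O[Si](CC)(CC)CC)(C)CCO
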